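With the oxolane numbered O1–C2(aryl)–C3(methyl)–C4–C5H2 and the carbinol carbon called C7′, the target is 2S,3S,4R,7′R (2,3-trans, 3,4-cis). The route exploits the fact that C5 is a methylene whose only neighbours are O1 and C4, so it can be delivered as CO. One palladium-catalysed cyclocarbonylation of an anti homopropargylic alcohol makes O1–C5 and C4–C5, closes the five-membered ring as a lactone and fixes the C4=C7′ alkene as E. That geometry, with the C3 methyl, later sets C4 and C7′ in one syn hydroboration. The precursor, (1S,2S)-1,4-bis(3,4-dimethoxyphenyl)-2-methylbut-3-yn-1-ol, already holds C2 and C3 and carries C4/C7′ as an aryl alkyne.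

Key step: step 4

Remark: the zinc species of step 2 is drawn as allenyl(ethyl)zinc; whether zinc carries ethyl or mesylate does not change the stereochemical course. The ring numbering above is used throughout.

Step 1
Reactants: 1 (R)-but-3-yn-2-ol
Product: 2 (R)-but-3-yn-2-yl methanesulfonate
Conditions: MsCl, Et3N, CH2Cl2, −78 → 0 °C; used crude
Reagents that add atoms: methanesulfonyl chloride, CS(=O)(=O)Cl
Why: O-Sulfonylation of the secondary propargylic alcohol leaves the C–O bond intact, so the R configuration is carried into the leaving group needed for the next step.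

Step 2
Reactants: 2 (R)-but-3-yn-2-yl methanesulfonate; 3 veratraldehyde
Product: 5 (1S,2S)-1-(3,4-dimethoxyphenyl)-2-methylbut-3-yn-1-ol, via allenyl(ethyl)zinc 4 (not isolated)
Conditions: Pd(OAc)2 (5 mol %), PPh3 (5 mol %), Et2Zn (3 equiv), THF, −78 → −20 °C; NH4Cl aq
Reagents that add atoms: none
Why: Marshall–Tamaru propargylation: zerovalent palladium formed in situ displaces the mesylate in an anti SN2′ sense, transmetalation with Et2Zn gives the configurationally defined allenylzinc 4, and its cyclic SE2′ addition to the aldehyde keeps the aryl group away from the allenyl methyl, which should give the anti adduct with net inversion at the methyl-bearing carbon (future C3 = S, future C2 = S).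

Step 3
Reactants: 5 (1S,2S)-1-(3,4-dimethoxyphenyl)-2-methylbut-3-yn-1-ol; 6 4-iodoveratrole
Product: 7 (1S,2S)-1,4-bis(3,4-dimethoxyphenyl)-2-methylbut-3-yn-1-ol
Conditions: PdCl2(PPh3)2 (2 mol %), CuI (4 mol %), Et3N, THF, degassed, rt → 40 °C
Reagents that add atoms: none
Why: Sonogashira coupling of the terminal alkyne with the aryl iodide runs under mild amine base, where the free carbinol, the propargylic C–H and both stereocentres are spectators.

Step 4
Reactants: 7 (1S,2S)-1,4-bis(3,4-dimethoxyphenyl)-2-methylbut-3-yn-1-ol; 8 carbon monoxide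
Product: 9 (3E,4S,5S)-3-(3,4-dimethoxybenzylidene)-5-(3,4-dimethoxyphenyl)-4-methyloxolan-2-one
Conditions: PdI2 (5 mol %), PBu3 (10 mol %), CO (7 atm), MeCN, 75 °C
Reagents that add atoms: none
Why: Palladium-catalysed cyclocarbonylation of a but-3-yn-1-ol: the C2 hydroxyl and CO form an alkoxycarbonylpalladium species that adds syn across the tethered alkyne, and protonolysis of the vinylpalladium releases the lactone (a palladium hydride addition, CO insertion and lactonisation would converge on the same product). The closest known reaction type is the conversion of but-3-yn-1-ols, internal alkynes included, into (E)-α-alkylidene-γ-butyrolactones with phosphine-ligated palladium halides under CO. The five-membered lactone closes 5-exo-dig, acyl carbon C5 bonding to alkyne carbon C4; a 6-endo closure would need a trans double bond inside a six-membered ring and is excluded for a syn addition. No stereocentre is created: C2 and C3 pass through untouched because no bond to either is broken, and the only new stereo-element, the alkene, is E because C5 and the vinylic hydrogen arrive on the same side. The step needs carbonylation to beat 5-endo oxypalladation (which would give a dihydrofuran) and the exocyclic alkene must not migrate into the ring; phosphine ligation, CO pressure, a base-free medium and the three-atom hydroxyl-to-alkyne tether should secure this.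

Step 5
Reactants: 9 (3E,4S,5S)-3-(3,4-dimethoxybenzylidene)-5-(3,4-dimethoxyphenyl)-4-methyloxolan-2-one
Product: 10 (1S,2S,3E)-1,4-bis(3,4-dimethoxyphenyl)-3-(hydroxymethyl)-2-methylbut-3-en-1-ol
Conditions: i-Bu2AlH (4 equiv), CH2Cl2, −78 → 0 °C; aqueous potassium sodium tartrate
Reagents that add atoms: none
Why: Excess i-Bu2AlH reduces the α,β-unsaturated lactone in the 1,2 sense through the lactol to the allylic 1,4-diol, leaving the trisubstituted alkene and both stereocentres untouched.

Step 6
Reactants: 10 (1S,2S,3E)-1,4-bis(3,4-dimethoxyphenyl)-3-(hydroxymethyl)-2-methylbut-3-en-1-ol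
Product: 11 (2S,3S,4E)-4-(3,4-dimethoxybenzylidene)-2-(3,4-dimethoxyphenyl)-3-methyloxolane
Conditions: PPh3, DIAD, THF, 0 °C → rt
Reagents that add atoms: none
Why: Mitsunobu cyclodehydration: the unhindered primary allylic hydroxyl becomes the oxyphosphonium leaving group and is displaced 5-exo-tet at C5 by the C2 hydroxyl, so the C2–O bond is never broken and C2 stays S, while the neutral medium avoids ionising the electron-rich benzylic and cinnamylic positions.

Step 7
Reactants: 11 (2S,3S,4E)-4-(3,4-dimethoxybenzylidene)-2-(3,4-dimethoxyphenyl)-3-methyloxolane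
Product: 13 (R)-(3,4-dimethoxyphenyl)[(3R,4S,5S)-5-(3,4-dimethoxyphenyl)-4-methyloxolan-3-yl]methanol, via benzylic monoalkylborane 12 (not isolated)
Conditions: BH3·THF (3 equiv), THF, 0 °C → rt; then NaOH aq, H2O2, 0 °C → rt
Reagents that add atoms: hydrogen peroxide, OO
Why: Hydroboration–oxidation of a trisubstituted styrenyl alkene puts boron on the less substituted benzylic carbon C7′ and hydrogen on C4 in one syn addition from the face opposite the C3 methyl, which A(1,3) strain with the cis aryl of the E alkene holds pseudo-axial, so C4 (R, 3,4-cis) and, after oxidation with retention, C7′ (R) are set together; the ring is closed first because an open-chain A(1,3) model predicts attack on the other face.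

Compound list
1 | (R)-but-3-yn-2-ol | C[C@@H](O)C#C | starting material
2 | (R)-but-3-yn-2-yl methanesulfonate | C[C@@H](OS(C)(=O)=O)C#C | intermediate
3 | veratraldehyde (3,4-dimethoxybenzaldehyde) | COc1ccc(C=O)cc1OC | starting material
4 | (aS)-buta-1,2-dien-1-yl(ethyl)zinc (P helix; not isolated) | CC[Zn]C([H])=[C@@]=C([H])C | intermediate
5 | (1S,2S)-1-(3,4-dimethoxyphenyl)-2-methylbut-3-yn-1-ol (anti) | COc1ccc([C@@H](O)[C@@H](C)C#C)cc1OC | intermediate
6 | 4-iodoveratrole (4-iodo-1,2-dimethoxybenzene) | COc1ccc(I)cc1OC | starting material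
7 | (1S,2S)-1,4-bis(3,4-dimethoxyphenyl)-2-methylbut-3-yn-1-ol (anti) | COc1ccc([C@@H](O)[C@@H](C)C#Cc2ccc(OC)c(OC)c2)cc1OC | intermediate
8 | carbon monoxide | [C-]#[O+] | starting material
9 | (3E,4S,5S)-3-(3,4-dimethoxybenzylidene)-5-(3,4-dimethoxyphenyl)-4-methyloxolan-2-one | COc1ccc([C@H]2OC(=O)/C(=C/c3ccc(OC)c(OC)c3)[C@@H]2C)cc1OC | intermediate
10 | (1S,2S,3E)-1,4-bis(3,4-dimethoxyphenyl)-3-(hydroxymethyl)-2-methylbut-3-en-1-ol | COc1ccc([C@@H](O)[C@@H](C)/C(CO)=C\c3ccc(OC)c(OC)c3)cc1OC | intermediate
11 | (2S,3S,4E)-4-(3,4-dimethoxybenzylidene)-2-(3,4-dimethoxyphenyl)-3-methyloxolane | COc1ccc([C@H]2OC/C(=C/c3ccc(OC)c(OC)c3)[C@@H]2C)cc1OC | intermediate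
12 | {(R)-(3,4-dimethoxyphenyl)[(3R,4S,5S)-5-(3,4-dimethoxyphenyl)-4-methyloxolan-3-yl]methyl}borane (not isolated) | COc1ccc([C@H]2OC[C@H]([C@@H](B)c3ccc(OC)c(OC)c3)[C@@H]2C)cc1OC | intermediate
13 | (R)-(3,4-dimethoxyphenyl)[(3R,4S,5S)-5-(3,4-dimethoxyphenyl)-4-methyloxolan-3-yl]methanol (2S,3S,4R,7′R in the numbering used here) | COc1ccc([C@H]2OC[C@H]([C@@H](O)c3ccc(OC)c(OC)c3)[C@@H]2C)cc1OC | target

Total steps: 7. Longest linear sequence: 7 steps (1 → 13).

Steps most likely to fail

1. Step 4 (key step). The carbonylation may stall on the internal, electron-rich aryl alkyne or be diverted into 5-endo cycloisomerisation. Traces of HI from PdI2 may ionise the electron-rich benzylic carbinol, and migration of the exocyclic alkene into the ring would erase C3. The fallback sets out from 5 and comes back at 9, and needs neither CO nor 6. Ruthenium-catalysed oxidative cyclisation of the terminal homopropargylic alcohol through a vinylidene (CpRuCl(cod) cat., P(2-furyl)3, N-hydroxysuccinimide, Bu4NBr, NaHCO3, DMF–H2O, 95 °C) should give (4S,5S)-5-(3,4-dimethoxyphenyl)-4-methyloxolan-2-one F1. Aldol addition of its lithium enolate (LiN(SiMe3)2, THF, −78 °C) to veratraldehyde 3 should give (4S,5S)-5-(3,4-dimethoxyphenyl)-3-[(3,4-dimethoxyphenyl)(hydroxy)methyl]-4-methyloxolan-2-one F2, as a mixture at the two new centres, which the next operation removes. Mesylation (MsCl, Et3N, CH2Cl2, 0 °C) to the corresponding methanesulfonate F3 and E1cB elimination with DBU should then give the thermodynamically preferred E-benzylidene lactone 9. Here C5 comes from the alkyne terminus and C7′ with its aryl from the aldehyde.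

2. Step 7. Facial discrimination may be insufficient, because the C2 aryl lies on the face the borane must use, and some boron may go to C4. The fallback sets out from 11 and comes back at 13 by moving stereocontrol from the substrate to the reagent. It is an asymmetric hydroboration with monoisopinocampheylborane (IpcBH2, THF, −25 °C; then NaOH, H2O2). The enantiomer derived from (+)-α-pinene is predicted, by analogy with its known preference on 2-methylbut-2-ene, to deliver boron to the required face of C7′; both antipodes would be tried to find the matched pair. The bulk of this monoalkylborane should also sharpen the placement of boron at C7′. The fallback makes no compound outside the list (F0).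

3. Step 2. The anti preference may erode, and addition may be slow, with the electron-rich aromatic aldehyde; chirality transfer from the mesylate may also be incomplete. The fallback sets out from 3 and comes back at 5.
- Brown crotylboration with (E)-crotyldiisopinocampheylborane (from trans-but-2-ene, n-BuLi/KOt-Bu, (−)-Ipc2BOMe, BF3·OEt2; THF, −78 °C; NaOH/H2O2 work-up) should give the anti homoallylic alcohol (1S,2S)-1-(3,4-dimethoxyphenyl)-2-methylbut-3-en-1-ol F4.
- Silylation (t-BuMe2SiCl, imidazole, DMF) should give tert-butyl{[(1S,2S)-1-(3,4-dimethoxyphenyl)-2-methylbut-3-en-1-yl]oxy}dimethylsilane F5.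
- Lemieux–Johnson cleavage (OsO4 cat., NaIO4, 2,6-lutidine, dioxane–H2O), which spares the electron-rich rings, should give (2R,3S)-3-[(tert-butyldimethylsilyl)oxy]-3-(3,4-dimethoxyphenyl)-2-methylpropanal F6.
- Ohira–Bestmann homologation (dimethyl (1-diazo-2-oxopropyl)phosphonate, K2CO3, MeOH, 0 °C → rt) should give tert-butyl{[(1S,2S)-1-(3,4-dimethoxyphenyl)-2-methylbut-3-yn-1-yl]oxy}dimethylsilane F7.
- Bu4NF in THF should return alkynol 5.

Further compounds
F1 | step 4 | (4S,5S)-5-(3,4-dimethoxyphenyl)-4-methyloxolan-2-one | COc1ccc([C@H]2OC(=O)C[C@@H]2C)cc1OC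
F2 | step 4 | (4S,5S)-5-(3,4-dimethoxyphenyl)-3-[(3,4-dimethoxyphenyl)(hydroxy)methyl]-4-methyloxolan-2-one (C3 and carbinol centre undefined) | COc1ccc([C@H]2OC(=O)C(C(O)c3ccc(OC)c(OC)c3)[C@@H]2C)cc1OC
F3 | step 4 | (3,4-dimethoxyphenyl)[(4S,5S)-5-(3,4-dimethoxyphenyl)-4-methyl-2-oxooxolan-3-yl]methyl methanesulfonate (same two centres undefined) | COc1ccc([C@H]2OC(=O)C(C(OS(C)(=O)=O)c3ccc(OC)c(OC)c3)[C@@H]2C)cc1OC
F0 | step 7 | none | none
F4 | step 2 | (1S,2S)-1-(3,4-dimethoxyphenyl)-2-methylbut-3-en-1-ol | COc1ccc([C@@H](O)[C@@H](C)C=C)cc1OC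
F5 | step 2 | tert-butyl{[(1S,2S)-1-(3,4-dimethoxyphenyl)-2-methylbut-3-en-1-yl]oxy}dimethylsilane | COc1ccc([C@@H](O[Si](C)(C)C(C)(C)C)[C@@H](C)C=C)cc1OC
F6 | step 2 | (2R,3S)-3-[(tert-butyldimethylsilyl)oxy]-3-(3,4-dimethoxyphenyl)-2-methylpropanal | COc1ccc([C@@H](O[Si](C)(C)C(C)(C)C)[C@@H](C)C=O)cc1OC
F7 | step 2 | tert-butyl{[(1S,2S)-1-(3,4-dimethoxyphenyl)-2-methylbut-3-yn-1-yl]oxy}dimethylsilane | COc1ccc([C@@H](O[Si](C)(C)C(C)(C)C)[C@@H](C)C#C)cc1OC
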